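## Retrosynthetic overview

1. Target 18 comes from its silyl ether 17, which is cut at the C2'–C3' bond of the diene (Heck disconnection) into the (R)-2-vinylchroman 8 and the (Z)-alkenyl iodide 16; 16 is made from β-homocyclocitral 9 and propyne 12 by carbocupration and iodination.
2. 8 comes from the (S)-2-vinyl-2H-chromene 7 by reduction of the styrenyl C3=C4 bond only.
3. 7 comes from the achiral triene 6 by a desymmetrising ring-closing metathesis that forms C3=C4 and closes ring B (the pyran ring).
4. Feature used: C2 (chroman numbering O1, C2, C3, C4, C4a, C8a) is a quaternary carbon bonded to O1, a methyl group and two two-carbon arms, C3–C4 inside ring B and C1'=C2' of the side chain. Written as two vinyl groups, these arms make C2 the prochiral carbinol carbon of an aryl ether of 3-methylpenta-1,4-dien-3-ol, and choosing one vinyl group for closure onto the benzylic carbon C4 creates the stereocentre.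
5. 6 comes from 2-fluoro-5-hydroxybenzaldehyde 1 and dienol 3 (silylation, SNAr, Wittig); ring A (arene) and ring C (cyclohexene) are bought, and ring B is the only ring formed (step 4).

Key step: step 4

Remark: the sense of induction of the chiral molybdenum complex on triene 6 cannot be assigned beforehand, so the biphenolate antipode that gives (S)-7 is to be fixed by an analytical run (both antipodes of the ligand are accessible).

## Route

Step 1
Reactants: 1 2-fluoro-5-hydroxybenzaldehyde
Product: 2 2-fluoro-5-[(triisopropylsilyl)oxy]benzaldehyde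
Conditions: TIPSCl, imidazole, DMF, 0 °C → rt
Reagents that add atoms: triisopropylsilyl chloride, CC(C)[Si](Cl)(C(C)C)C(C)C
Why: Imidazole-promoted O-silylation of a phenol; the bulky triisopropylsilyl ether is chosen because it has to resist a hindered alkoxide (step 2), an ylide (step 3) and the molybdenum alkylidene (step 4) and still fall to fluoride at the end.

Step 2
Reactants: 2 2-fluoro-5-[(triisopropylsilyl)oxy]benzaldehyde; 3 3-methylpenta-1,4-dien-3-ol
Product: 5 2-[(3-methylpenta-1,4-dien-3-yl)oxy]-5-[(triisopropylsilyl)oxy]benzaldehyde, via potassium alkoxide 4 (not isolated)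
Conditions: 3 (1.2 equiv), KH (1.1 equiv), THF, 0 °C; then 2, 18-crown-6 (0.1 equiv), 0 → 40 °C
Reagents that add atoms: potassium hydride, [K+].[H-] (its potassium stays only in intermediate 4)
Why: Nucleophilic aromatic substitution by addition–elimination, in which the ortho-formyl group stabilises the Meisenheimer adduct and fluoride is the best leaving group, while the tertiary alkoxide has no carbinol hydrogen to reduce the aldehyde and adds to it only reversibly, and the hindered alkoxide, the triisopropylsilyl group and the mild temperature should keep silyl transfer and aromatic Claisen rearrangement slow.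

Step 3
Reactants: 5 2-[(3-methylpenta-1,4-dien-3-yl)oxy]-5-[(triisopropylsilyl)oxy]benzaldehyde
Product: 6 triisopropyl{4-[(3-methylpenta-1,4-dien-3-yl)oxy]-3-vinylphenoxy}silane
Conditions: Ph3PCH3Br, NaHMDS, THF, 0 °C; then 5, 0 °C → rt
Reagents that add atoms: methyltriphenylphosphonium bromide, C[P+](c1ccccc1)(c1ccccc1)c1ccccc1.[Br-]
Why: Wittig methylenation of a non-enolisable aryl aldehyde with an unstabilised ylide, to which the aryl silyl ether and the bis-allylic ether are inert at 0 °C.

Step 4
Reactants: 6 triisopropyl{4-[(3-methylpenta-1,4-dien-3-yl)oxy]-3-vinylphenoxy}silane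
Product: 7 (S)-triisopropyl[(2-methyl-2-vinyl-2H-chromen-6-yl)oxy]silane
Conditions: Mo(N-2,6-i-Pr2C6H3)(CHCMe2Ph)(3,3'-di-t-Bu-5,5',6,6'-Me4-biphenyl-2,2'-diolate), one enantiomer (5 mol%), C6H6, 22 °C, N2, vessel open to let ethene leave
Reagents that add atoms: none
Why: The molybdenum neophylidene first exchanges with the least hindered alkene, the styrene CH=CH2 on ring A, to give an arylidene centred on C4, which adds to one of the two vinyl groups on the carbinol carbon in a [2+2] step to a molybdacyclobutane, and cycloreversion releases the C3=C4 alkene and Mo=CH2, the net loss being ethene. The closest known reaction type is the catalytic enantioselective ring-closing metathesis of achiral trienes with chiral hexavalent molybdenum imido alkylidene biphenolates, which gives unsaturated six-membered cyclic tertiary ethers by selection between two enantiotopic alkenes, together with the ring-closing metathesis of allyl 2-vinylphenyl ethers to 2H-chromenes. Ring B is closed by alkene metathesis between the benzylic carbon C4 and the internal carbon C3 of the chosen vinyl group, a six-membered closure in which the new alkene is necessarily cis and conjugated with ring A. No bond is made or broken at C2: the stereocentre results from the choice of vinyl group, and this choice is made in the chiral pocket of the biphenolate and the arylimido ligand, which makes the two diastereomeric molybdacyclobutanes unequal in energy. The step needs group selectivity between the enantiotopic vinyl groups and site selectivity for loading at the styrene; the quaternary carbon shields both vinyl groups against intermolecular metathesis and first loading, the two geminal vinyl groups cannot close a ring with each other, and escape of ethene makes the closure irreversible. The vinyl group left over is the handle for the side chain.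

Step 5
Reactants: 7 (S)-triisopropyl[(2-methyl-2-vinyl-2H-chromen-6-yl)oxy]silane
Product: 8 (R)-triisopropyl[(2-methyl-2-vinylchroman-6-yl)oxy]silane
Conditions: Mn(dpm)3 (dpm = dipivaloylmethanate, 10 mol%), PhSiH3 (1.0 equiv), t-BuOOH, i-PrOH, 22 °C, Ar
Reagents that add atoms: none
Why: Mukaiyama-type metal-hydride hydrogen-atom-transfer hydrogenation, in which the manganese hydride delivers a hydrogen atom to C3 because this gives the benzylic C4 radical, whereas the vinyl group on the quaternary C2 would give only an unstabilised secondary radical and should react far more slowly when the silane is limited; C2 is untouched, and its descriptor changes from S to R only because C3 drops below the vinyl group in CIP rank.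

Step 6
Reactants: 9 2-(2,6,6-trimethylcyclohex-1-en-1-yl)acetaldehyde (β-homocyclocitral)
Product: 10 2-(2,6,6-trimethylcyclohex-1-en-1-yl)ethan-1-ol
Conditions: NaBH4, MeOH, 0 °C
Reagents that add atoms: none
Why: Borohydride reduction of the aldehyde, under cold methanolic conditions that leave the tetrasubstituted ring alkene of the β,γ-unsaturated aldehyde in place.

Step 7
Reactants: 10 2-(2,6,6-trimethylcyclohex-1-en-1-yl)ethan-1-ol
Product: 11 2-(2-bromoethyl)-1,3,3-trimethylcyclohex-1-ene
Conditions: CBr4, PPh3, CH2Cl2, 0 °C → rt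
Reagents that add atoms: carbon tetrabromide, BrC(Br)(Br)Br
Why: Appel bromination of a primary alcohol (SN2 displacement of the alkoxyphosphonium ion by bromide) under neutral conditions, so that no cationic chemistry of the ring C alkene can intervene.

Step 8
Reactants: 11 2-(2-bromoethyl)-1,3,3-trimethylcyclohex-1-ene; 12 propyne
Product: 16 (Z)-2-(4-iodo-3-methylbut-3-en-1-yl)-1,3,3-trimethylcyclohex-1-ene, via Grignard reagent 13 (not isolated), via alkylcopper 14 (not isolated), via (Z)-alkenylcopper 15 (not isolated)
Conditions: Mg, Et2O, reflux; CuBr·SMe2, Et2O/Me2S, −45 °C; 12 (excess), −25 °C; I2, THF, −50 → 0 °C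
Reagents that add atoms: iodine, II; magnesium, [Mg], and CuBr·SMe2, Br[Cu].CSC (their metal atoms stay only in intermediates 13 to 15)
Why: Normant carbocupration, in which the alkylcopper made from the Grignard reagent adds syn across propyne with the alkyl group going to the internal carbon and copper to the terminal carbon, so that chain and copper are cis, and iodinolysis with retention gives the (Z)-alkenyl iodide.

Step 9
Reactants: 8 (R)-triisopropyl[(2-methyl-2-vinylchroman-6-yl)oxy]silane; 16 (Z)-2-(4-iodo-3-methylbut-3-en-1-yl)-1,3,3-trimethylcyclohex-1-ene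
Product: 17 (R)-triisopropyl({2-methyl-2-[(1E,3Z)-4-methyl-6-(2,6,6-trimethylcyclohex-1-en-1-yl)hexa-1,3-dien-1-yl]chroman-6-yl}oxy)silane
Conditions: Pd(OAc)2 (10 mol%), Ag2CO3 (1.0 equiv), 16 (1.3 equiv), DMF, 45 °C, dark
Reagents that add atoms: none
Why: Heck alkenylation, in which oxidative addition of the alkenyl iodide to zerovalent palladium with retention, syn carbopalladation that places the alkenyl group on the unhindered terminal carbon C2', and syn β-hydride elimination, which can only take a hydrogen from C2' because C2 is quaternary, give the (1'E) alkene while the (3'Z) geometry of 16 is carried over; silver carbonate removes iodide and curbs hydridopalladium re-addition.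

Step 10
Reactants: 17 (R)-triisopropyl({2-methyl-2-[(1E,3Z)-4-methyl-6-(2,6,6-trimethylcyclohex-1-en-1-yl)hexa-1,3-dien-1-yl]chroman-6-yl}oxy)silane
Product: 18 (R)-2-methyl-2-[(1E,3Z)-4-methyl-6-(2,6,6-trimethylcyclohex-1-en-1-yl)hexa-1,3-dien-1-yl]chroman-6-ol (CNP0275099.1)
Conditions: Bu4NF, AcOH (1:1), THF, 0 °C
Reagents that add atoms: none
Why: Fluoride-induced cleavage of the aryl silyl ether, buffered with acetic acid so that the electron-rich chromanol is not left as an air-sensitive phenoxide and the diene and the tertiary dienyl aryl ether meet neither acid nor strong base.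

## Compound list

1 | 2-fluoro-5-hydroxybenzaldehyde | O=Cc1cc(O)ccc1F | starting material
2 | 2-fluoro-5-[(triisopropylsilyl)oxy]benzaldehyde | O=Cc1cc(O[Si](C(C)C)(C(C)C)C(C)C)ccc1F | intermediate
3 | 3-methylpenta-1,4-dien-3-ol | C=CC(C)(O)C=C | starting material
4 | potassium 3-methylpenta-1,4-dien-3-olate | C=CC(C)([O-])C=C.[K+] | intermediate (not isolated)
5 | 2-[(3-methylpenta-1,4-dien-3-yl)oxy]-5-[(triisopropylsilyl)oxy]benzaldehyde | O=Cc1cc(O[Si](C(C)C)(C(C)C)C(C)C)ccc1OC(C)(C=C)C=C | intermediate
6 | triisopropyl{4-[(3-methylpenta-1,4-dien-3-yl)oxy]-3-vinylphenoxy}silane | C=Cc1cc(O[Si](C(C)C)(C(C)C)C(C)C)ccc1OC(C)(C=C)C=C | intermediate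
7 | (S)-triisopropyl[(2-methyl-2-vinyl-2H-chromen-6-yl)oxy]silane | C=C[C@@]1(C)C=Cc2cc(O[Si](C(C)C)(C(C)C)C(C)C)ccc2O1 | intermediate
8 | (R)-triisopropyl[(2-methyl-2-vinylchroman-6-yl)oxy]silane | C=C[C@@]1(C)CCc2cc(O[Si](C(C)C)(C(C)C)C(C)C)ccc2O1 | intermediate
9 | 2-(2,6,6-trimethylcyclohex-1-en-1-yl)acetaldehyde (β-homocyclocitral) | CC1=C(CC=O)C(C)(C)CCC1 | starting material
10 | 2-(2,6,6-trimethylcyclohex-1-en-1-yl)ethan-1-ol | CC1=C(CCO)C(C)(C)CCC1 | intermediate
11 | 2-(2-bromoethyl)-1,3,3-trimethylcyclohex-1-ene | CC1=C(CCBr)C(C)(C)CCC1 | intermediate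
12 | propyne | CC#C | starting material
13 | [2-(2,6,6-trimethylcyclohex-1-en-1-yl)ethyl]magnesium bromide | CC1=C(CC[Mg]Br)C(C)(C)CCC1 | intermediate (not isolated)
14 | [2-(2,6,6-trimethylcyclohex-1-en-1-yl)ethyl]copper (magnesium bromide complex) | CC1=C(CC[Cu])C(C)(C)CCC1 | intermediate (not isolated)
15 | [(Z)-2-methyl-4-(2,6,6-trimethylcyclohex-1-en-1-yl)but-1-en-1-yl]copper | CC1=C(CC/C(C)=C\[Cu])C(C)(C)CCC1 | intermediate (not isolated)
16 | (Z)-2-(4-iodo-3-methylbut-3-en-1-yl)-1,3,3-trimethylcyclohex-1-ene | CC1=C(CC/C(C)=C\I)C(C)(C)CCC1 | intermediate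
17 | (R)-triisopropyl({2-methyl-2-[(1E,3Z)-4-methyl-6-(2,6,6-trimethylcyclohex-1-en-1-yl)hexa-1,3-dien-1-yl]chroman-6-yl}oxy)silane | CC1=C(CC/C(C)=C\C=C\[C@@]2(C)CCc3cc(O[Si](C(C)C)(C(C)C)C(C)C)ccc3O2)C(C)(C)CCC1 | intermediate
18 | (R)-2-methyl-2-[(1E,3Z)-4-methyl-6-(2,6,6-trimethylcyclohex-1-en-1-yl)hexa-1,3-dien-1-yl]chroman-6-ol | CC1=C(CC/C(C)=C\C=C\[C@@]2(C)CCc3cc(O)ccc3O2)C(C)(C)CCC1 | target

## Step count and risks

Total step count: 10 (steps 1 to 5 for the chroman half, steps 6 to 8 for the iodide, steps 9 and 10 for union and deprotection).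
Longest linear sequence: 7 steps (1, 2, 3, 4, 5, 9, 10) from 2-fluoro-5-hydroxybenzaldehyde.

Steps most likely to fail:

1. Step 4. What may go wrong: weak discrimination between the two enantiotopic vinyl groups when the molybdacyclobutane forms on this aryl-linked triene, or slow turnover because ethene or the styrene holds the metal. Fallback (resolution in place of asymmetric catalysis): it sets out from 6. Ring closure with the achiral ruthenium carbene RuCl2(=CHPh)(PCy3)(H2IMes), the second-generation Grubbs catalyst, in CH2Cl2 at 40 °C should give racemic triisopropyl[(2-methyl-2-vinyl-2H-chromen-6-yl)oxy]silane F1. Preparative chromatography on a cellulose tris(3,5-dimethylphenylcarbamate) stationary phase (hexane/i-PrOH) then separates the enantiomers; the (S)-enantiomer is 7, where the route is rejoined, and (R)-triisopropyl[(2-methyl-2-vinyl-2H-chromen-6-yl)oxy]silane F2 is set aside.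

2. Step 9. What may go wrong: β-aryloxide elimination from the alkylpalladium intermediate with opening of ring B, ionisation of the tertiary allylic aryl ether by zerovalent palladium with loss of configuration at C2, or Z-to-E isomerisation of the trisubstituted alkene through hydridopalladium re-addition. Fallback (two sp2 partners joined by cross-coupling instead of alkene insertion): it sets out from 8 and 16. Lemieux–Johnson oxidation of the vinyl group of 8 (OsO4 cat., NaIO4, 2,6-lutidine, dioxane/H2O) should pass through 1-[(R)-2-methyl-6-(triisopropylsilyloxy)chroman-2-yl]ethane-1,2-diol F3 and give (R)-2-methyl-6-[(triisopropylsilyl)oxy]chroman-2-carbaldehyde F4, an aldehyde without α-hydrogen and so configurationally safe. Takai olefination (CrCl2, CHI3, THF, 0 °C) should convert it into (R)-{[2-((E)-2-iodovinyl)-2-methylchroman-6-yl]oxy}triisopropylsilane F5. In a second flask 16 is treated with t-BuLi (2 equiv, Et2O, −78 °C) to give [(Z)-2-methyl-4-(2,6,6-trimethylcyclohex-1-en-1-yl)but-1-en-1-yl]lithium F6 and then with ZnCl2 to give [(Z)-2-methyl-4-(2,6,6-trimethylcyclohex-1-en-1-yl)but-1-en-1-yl]zinc chloride F7. Negishi coupling of the two (Pd(PPh3)4, THF, rt) joins C2' to C3' with retention at both alkenes and comes back to the route at 17.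

3. Step 2. What may go wrong: slow substitution because the para-silyloxy group pushes electron density onto the carbon that bears fluorine, so that silyl transfer from the aryl oxygen to the alkoxide and hydride transfer between aldehyde molecules overtake it. Fallback (the oxygen para to the ether is introduced after the substitution): it sets out from 4, the potassium alkoxide of 3. With purchased 5-bromo-2-fluorobenzaldehyde, whose bromine activates and cannot be transferred (THF, 0 °C), it should give 5-bromo-2-[(3-methylpenta-1,4-dien-3-yl)oxy]benzaldehyde F8. Wittig methylenation as in step 3 gives 4-bromo-1-[(3-methylpenta-1,4-dien-3-yl)oxy]-2-vinylbenzene F9. Bromine–lithium exchange (t-BuLi, Et2O, −78 °C) gives {4-[(3-methylpenta-1,4-dien-3-yl)oxy]-3-vinylphenyl}lithium F10, which is trapped with B(OMe)3 as dimethyl {4-[(3-methylpenta-1,4-dien-3-yl)oxy]-3-vinylphenyl}boronate F11 and oxidised in the same flask (H2O2, NaOH, 0 °C) to 4-[(3-methylpenta-1,4-dien-3-yl)oxy]-3-vinylphenol F12. Silylation as in step 1 (TIPSCl, imidazole, DMF) comes back to the route at 6.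

## Further compounds

F1 | step 4 | racemic triisopropyl[(2-methyl-2-vinyl-2H-chromen-6-yl)oxy]silane | C=CC1(C)C=Cc2cc(O[Si](C(C)C)(C(C)C)C(C)C)ccc2O1
F2 | step 4 | (R)-triisopropyl[(2-methyl-2-vinyl-2H-chromen-6-yl)oxy]silane | C=C[C@]1(C)C=Cc2cc(O[Si](C(C)C)(C(C)C)C(C)C)ccc2O1
F3 | step 9 | 1-[(R)-2-methyl-6-(triisopropylsilyloxy)chroman-2-yl]ethane-1,2-diol (both epimers at the new carbinol carbon) | OCC(O)[C@@]1(C)CCc2cc(O[Si](C(C)C)(C(C)C)C(C)C)ccc2O1
F4 | step 9 | (R)-2-methyl-6-[(triisopropylsilyl)oxy]chroman-2-carbaldehyde | O=C[C@@]1(C)CCc2cc(O[Si](C(C)C)(C(C)C)C(C)C)ccc2O1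
F5 | step 9 | (R)-{[2-((E)-2-iodovinyl)-2-methylchroman-6-yl]oxy}triisopropylsilane | I/C=C/[C@@]1(C)CCc2cc(O[Si](C(C)C)(C(C)C)C(C)C)ccc2O1
F6 | step 9 | [(Z)-2-methyl-4-(2,6,6-trimethylcyclohex-1-en-1-yl)but-1-en-1-yl]lithium | CC1=C(CC/C(C)=C\[Li])C(C)(C)CCC1
F7 | step 9 | [(Z)-2-methyl-4-(2,6,6-trimethylcyclohex-1-en-1-yl)but-1-en-1-yl]zinc chloride | CC1=C(CC/C(C)=C\[Zn]Cl)C(C)(C)CCC1
F8 | step 2 | 5-bromo-2-[(3-methylpenta-1,4-dien-3-yl)oxy]benzaldehyde | O=Cc1cc(Br)ccc1OC(C)(C=C)C=C
F9 | step 2 | 4-bromo-1-[(3-methylpenta-1,4-dien-3-yl)oxy]-2-vinylbenzene | C=Cc1cc(Br)ccc1OC(C)(C=C)C=C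
F10 | step 2 | {4-[(3-methylpenta-1,4-dien-3-yl)oxy]-3-vinylphenyl}lithium | C=Cc1cc([Li])ccc1OC(C)(C=C)C=C
F11 | step 2 | dimethyl {4-[(3-methylpenta-1,4-dien-3-yl)oxy]-3-vinylphenyl}boronate | C=Cc1cc(B(OC)OC)ccc1OC(C)(C=C)C=C
F12 | step 2 | 4-[(3-methylpenta-1,4-dien-3-yl)oxy]-3-vinylphenol | C=Cc1cc(O)ccc1OC(C)(C=C)C=C
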